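**Plan**

1. Cuts, in retrosynthetic order: C3–O and C4–Br together (anti addition of Br/OH to a ring-A diene), then C1–CH3 and the ring-B C10–Br bond (both from ketones), then C5–C6, last C1–C6 (alkenylmetal plus ketone).
2. Enabling feature: in ring A, C1(Me)=C2–C3(OH)–C4(Br)–C5(Me)2–C6, the bond C5–C6 joins the gem-dimethyl carbon to the spiro atom. C1, the other ring-A neighbour of C6, can be a carbinol carbon before and a ketone after a 1,2-shift of C5 onto a C6=C7 alkene of ring B (C6–C7–C8–C9(Me)=C10(Br)–C11).
3. Forward: a ring-B alkenyl bromide is added to a cyclopentanone (C1–C6); the bromonium-triggered ring expansion then forms ring A and the spiro centre in one step. Ring B is carried to the bromoalkene, ring A to the C1-methyl diene, and the bromohydrin is added last.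
4. Stereochemistry: C6 (and the transient C7) come from catalyst-controlled bromine delivery with anti migration, both carbinol epimers converging. C3 and C4 come from anti addition across C3=C4 on the faces fixed by the spiro centre.

Key step: step 5

Remark on locants: ring A is C1–C5, the spiro atom is C6, ring B is C7–C11; all spiro[5.5]undecane names below use this numbering, in which the target is (3S,4S,6S)-4,10-dibromo-1,5,5,9-tetramethylspiro[5.5]undeca-1,9-dien-3-ol.
Assumption: the sense of induction of the cinchona catalyst on this substrate has to be assigned by experiment; the route is written for (DHQD)2PHAL, and the pseudoenantiomer (DHQ)2PHAL is used if the opposite sense is found.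
Assumption: ketalisation of the 3-bromo enone places the double bond β,γ to the ketal carbon, as is general for 3-substituted cyclohex-2-enones; any α,β-isomer is removed at that stage.
Remark: the C9 methyl centre is racemic and uncontrolled from step 2 onward; it is erased in step 8, so the C9 epimers converge.

**Step 1**
Reactants: 1 4,4-dimethylcyclopentane-1,3-dione; 2 ethylene glycol
Product: 3 8,8-dimethyl-1,4-dioxaspiro[4.4]nonan-7-one
Conditions: 2 (1.1 equiv), p-toluenesulfonic acid monohydrate (TsOH·H2O, cat.), benzene, reflux, Dean–Stark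
Reagents that add atoms: ethylene glycol (2), OCCO
Why: Acid-catalysed ketalisation with azeotropic removal of water: the enolised dione is first O-alkylated to the 2-hydroxyethyl enol ether at the oxygen remote from the gem-dimethyl group, which then closes to the dioxolane, so that the hindered carbonyl next to CMe2 remains free.

**Step 2**
Reactants: 4 3-bromocyclohex-2-en-1-one
Product: 5 rac-3-bromo-6-methylcyclohex-2-en-1-one
Conditions: LiN(i-Pr)2 (LDA, 1.05 equiv), THF, −78 °C; MeI, DMPU, −78 → −20 °C
Reagents that add atoms: iodomethane, CI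
Why: Kinetic deprotonation of the β-bromo enone at its α′-methylene gives the cross-conjugated lithium enolate, which is C-methylated by iodomethane (enolate alkylation); the new stereocentre, later C9, is racemic and is erased in step 8.

**Step 3**
Reactants: 5 rac-3-bromo-6-methylcyclohex-2-en-1-one; 2 ethylene glycol
Product: 6 rac-7-bromo-10-methyl-1,4-dioxaspiro[4.5]dec-7-ene
Conditions: 2 (3 equiv), TsOH·H2O (cat.), benzene, reflux, Dean–Stark
Reagents that add atoms: ethylene glycol (2), OCCO
Why: Ketalisation of a 3-substituted cyclohex-2-enone under Dean–Stark conditions runs through the dienol ether and delivers the β,γ-unsaturated ketal, which places the bromine-bearing carbon (later C6) and the neighbouring CH (later C7) in the double bond.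

**Step 4**
Reactants: 6 rac-7-bromo-10-methyl-1,4-dioxaspiro[4.5]dec-7-ene; 3 8,8-dimethyl-1,4-dioxaspiro[4.4]nonan-7-one
Product: 9 8,8-dimethyl-7-(10-methyl-1,4-dioxaspiro[4.5]dec-7-en-7-yl)-1,4-dioxaspiro[4.4]nonan-7-ol (mixture of the four stereoisomers), via alkenyllithium 7 (not isolated), via alkenylcerium dichloride 8 (not isolated)
Conditions: t-BuLi (2.1 equiv), THF, −78 °C; anhydrous CeCl3, −78 °C; then 3, −78 → 0 °C; aq NH4Cl
Reagents that add atoms: none
Why: Bromine–lithium exchange followed by transmetalation to the weakly basic alkenylcerium reagent allows 1,2-addition to the hindered and enolisable ketone 3 (organocerium carbonyl addition); the carbinol centre is formed without control because step 5 destroys it.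

**Step 5**
Reactants: 9 8,8-dimethyl-7-(10-methyl-1,4-dioxaspiro[4.5]dec-7-en-7-yl)-1,4-dioxaspiro[4.4]nonan-7-ol
Product: 10 (6S,7R)-7-bromo-5,5,9-trimethylspiro[5.5]undecane-1,3,10-trione 3,10-bis(ethylene ketal) (C9 epimers)
Conditions: N-bromosuccinimide (1.2 equiv), (DHQD)2PHAL [hydroquinidine 1,4-phthalazinediyl diether] (10 mol %), Na2CO3, CHCl3–toluene (1:1), −40 °C, dark
Reagents that add atoms: N-bromosuccinimide, O=C1CCC(=O)N1Br
Why: Proposed new method: the quinuclidine nitrogen of the catalyst takes Br+ from NBS and delivers it to C7 on one face of the trisubstituted C6=C7 alkene, and as positive charge builds at tertiary C6 the C1–C5 σ bond lying anti to the new C–Br bond shifts from C1 to C6 while the C1 hydroxyl becomes the C1 ketone (bromonium-triggered semipinacol rearrangement). The closest known reaction type is the catalytic enantioselective halogenation/semipinacol rearrangement of 1-(cycloalkenyl)cyclobutanols with cinchona-derived or chiral phosphate catalysts; a five-to-six expansion that funnels a racemic, unsymmetrical carbinol into one enantiomer has not been shown. Ring A closes by this 1,2-alkyl shift, that is by ring expansion of the cyclopentanol to the cyclohexanone and not by cyclisation of a chain, and the shift forms the C5–C6 bond between two quaternary carbons. C7 is set directly by the face of bromine delivery and C6 by the obligatory anti relationship of bromine and migrating C5, so both follow the catalyst; the carbinol configuration disappears in the C1 carbonyl, and the remote C9 methyl only leads to two C9 epimers that merge in step 8. The step needs migration of C5 and not of C2, which is secured because C5 is quaternary and carries positive charge better whereas C2 is a methylene deactivated by the adjacent ketal carbon, and because no second alkene or free nucleophile competes for the bromonium ion.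

**Step 6**
Reactants: 10 (6S,7R)-7-bromo-5,5,9-trimethylspiro[5.5]undecane-1,3,10-trione 3,10-bis(ethylene ketal)
Product: 11 (6R)-5,5,9-trimethylspiro[5.5]undecane-1,3,10-trione 3,10-bis(ethylene ketal) (C9 epimers)
Conditions: Bu3SnH (1.5 equiv, 0.5 M), azobisisobutyronitrile (AIBN, cat.), benzene, 80 °C
Reagents that add atoms: none
Why: Radical chain dehalogenation with tin hydride: the secondary C7 radical is reduced faster than it can undergo 1,2-acyl migration (Dowd–Beckwith pathway) when the stannane is kept concentrated, and the quaternary C6 centre is not involved.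

**Step 7**
Reactants: 11 (6R)-5,5,9-trimethylspiro[5.5]undecane-1,3,10-trione 3,10-bis(ethylene ketal)
Product: 13 (6R)-3-(2-methylpropoxy)-5,5,9-trimethylspiro[5.5]undec-2-ene-1,10-dione (C9 epimers), via trione 12 (not isolated)
Conditions: 2 M aq HCl, THF, 40 °C; extraction and evaporation; then i-BuOH, TsOH·H2O (cat.), benzene, reflux, Dean–Stark
Reagents that add atoms: water, O; 2-methylpropan-1-ol, CC(C)CO
Why: Aqueous acid cleaves both dioxolanes, and the enolised 1,3-dione is then etherified under acid catalysis at the less hindered C3 oxygen, as is usual for 4,4-disubstituted cyclohexane-1,3-diones, which leaves the hindered C1 carbonyl and the ring-B ketone free.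

**Step 8**
Reactants: 13 (6R)-3-(2-methylpropoxy)-5,5,9-trimethylspiro[5.5]undec-2-ene-1,10-dione
Product: 14 (6R)-3-(2-methylpropoxy)-5,5,9-trimethylspiro[5.5]undeca-2,8-diene-1,10-dione
Conditions: 2-iodoxybenzoic acid (IBX, 2.5 equiv), DMSO–toluene, 75 °C
Reagents that add atoms: none
Why: IBX dehydrogenation proceeds through the ketone enol and can only introduce the C8=C9 double bond, because the other α-carbon C11 is attached to the quaternary C6, so both C9 epimers converge on one enone.

**Step 9**
Reactants: 14 (6R)-3-(2-methylpropoxy)-5,5,9-trimethylspiro[5.5]undeca-2,8-diene-1,10-dione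
Product: 16 (6R)-3-(2-methylpropoxy)-5,5,9-trimethyl-1-oxospiro[5.5]undeca-2,9-dien-10-yl trifluoromethanesulfonate, via lithium enolate 15 (not isolated)
Conditions: LiBH(s-Bu)3 (L-Selectride, 1.05 equiv), THF, −78 °C; then N-(5-chloropyridin-2-yl)triflimide, −78 → 0 °C; aq NH4Cl
Reagents that add atoms: N-(5-chloropyridin-2-yl)-1,1,1-trifluoro-N-(trifluoromethylsulfonyl)methanesulfonamide, O=S(=O)(N(c1ccc(Cl)cn1)S(=O)(=O)C(F)(F)F)C(F)(F)F
Why: The hindered borohydride adds hydride in 1,4-fashion to the β-unsubstituted, α-methyl enone of ring B and gives the C9=C10 enolate regiospecifically, which is trapped on oxygen as the triflate, while the ring-A vinylogous ester (hindered C1 carbonyl, alkoxy-substituted β-carbon) is not reduced at −78 °C.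

**Step 10**
Reactants: 16 (6R)-3-(2-methylpropoxy)-5,5,9-trimethyl-1-oxospiro[5.5]undeca-2,9-dien-10-yl trifluoromethanesulfonate
Product: 17 (6R)-10-bromo-3-(2-methylpropoxy)-5,5,9-trimethylspiro[5.5]undeca-2,9-dien-1-one
Conditions: Ni(cod)2 [bis(1,5-cyclooctadiene)nickel] (10 mol %), LiBr (3 equiv), DMA–THF (1:3), 23 °C
Reagents that add atoms: lithium bromide, [Li+].[Br-]
Why: Nickel-catalysed halide exchange of an enol triflate: oxidative addition of zerovalent nickel into the C10–O bond, triflate/bromide exchange at nickel and reductive elimination give the tetrasubstituted bromoalkene without moving the double bond.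

**Step 11**
Reactants: 17 (6R)-10-bromo-3-(2-methylpropoxy)-5,5,9-trimethylspiro[5.5]undeca-2,9-dien-1-one
Product: 19 (6R)-10-bromo-1,5,5,9-tetramethylspiro[5.5]undeca-1,9-dien-3-one, via tertiary carbinol 18 (not isolated)
Conditions: MeLi (3 equiv), anhydrous CeCl3 (3 equiv), THF, −78 → 0 °C; then 1 M aq HCl, 23 °C
Reagents that add atoms: methyllithium, [Li]C; water, O
Why: The methylcerium reagent adds to the hindered C1 carbonyl without enolisation or bromine–metal exchange, and dilute acid then hydrolyses the enol ether and eliminates water (Stork–Danheiser transposition) to give the C1-methyl enone.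

**Step 12**
Reactants: 19 (6R)-10-bromo-1,5,5,9-tetramethylspiro[5.5]undeca-1,9-dien-3-one
Product: 20 N'-[(6R)-10-bromo-1,5,5,9-tetramethylspiro[5.5]undeca-1,9-dien-3-ylidene]-4-methylbenzenesulfonohydrazide
Conditions: TsNHNH2 (1.2 equiv), EtOH, 60 °C
Reagents that add atoms: 4-methylbenzenesulfonohydrazide, Cc1ccc(cc1)S(=O)(=O)NN
Why: Condensation of the unhindered C3 carbonyl with the sulfonyl hydrazide (hydrazone formation) is routine for 3,5,5-trisubstituted cyclohex-2-enones of the isophorone type.

**Step 13**
Reactants: 20 N'-[(6R)-10-bromo-1,5,5,9-tetramethylspiro[5.5]undeca-1,9-dien-3-ylidene]-4-methylbenzenesulfonohydrazide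
Product: 22 (6S)-10-bromo-1,5,5,9-tetramethylspiro[5.5]undeca-1,3,9-triene, via alkenyllithium 21 (not isolated)
Conditions: LiN(i-Pr)2 (LDA, 3 equiv), THF, −78 → 23 °C; then H2O
Reagents that add atoms: none
Why: Shapiro reaction: the dianion formed by deprotonation of N–H and of the α′-methylene C4 loses sulfinate and N2, and protonation of the resulting alkenyllithium gives the homoannular diene (the outcome known for isophorone tosylhydrazone), an amide base being used so that the ring-B C–Br bond is not exchanged.

**Step 14**
Reactants: 22 (6S)-10-bromo-1,5,5,9-tetramethylspiro[5.5]undeca-1,3,9-triene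
Product: 23 (3S,4S,6S)-4,10-dibromo-1,5,5,9-tetramethylspiro[5.5]undeca-1,9-dien-3-ol
Conditions: N-bromosuccinimide (1.05 equiv), THF–H2O (4:1), 0 °C, dark
Reagents that add atoms: N-bromosuccinimide, O=C1CCC(=O)N1Br; water, O
Why: Bromohydrin formation on a 1,3-diene: Br+ should add to the diene terminus C4 (which leaves the allyl cation with its tertiary end at C1) on the face away from the pseudo-axial C7 methylene of ring B, and water should open the bromonium ion at the adjacent allylic C3 from the opposite face, which is free of the pseudo-axial C5 methyl, so that C4–Br and C3–OH come out trans, both equatorial, and (3S,4S) relative to C6.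

**Compound list**

1 | 4,4-dimethylcyclopentane-1,3-dione | CC1(C)CC(=O)CC1=O | starting material
2 | ethylene glycol | OCCO | starting material
3 | 8,8-dimethyl-1,4-dioxaspiro[4.4]nonan-7-one | O=C1CC2(OCCO2)CC1(C)C | intermediate
4 | 3-bromocyclohex-2-en-1-one | O=C1C=C(Br)CCC1 | starting material
5 | rac-3-bromo-6-methylcyclohex-2-en-1-one | O=C1C=C(Br)CCC1C | intermediate
6 | rac-7-bromo-10-methyl-1,4-dioxaspiro[4.5]dec-7-ene | BrC1=CCC(C)C2(OCCO2)C1 | intermediate
7 | (10-methyl-1,4-dioxaspiro[4.5]dec-7-en-7-yl)lithium (racemic) | [Li]C1=CCC(C)C2(OCCO2)C1 | intermediate (not isolated)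
8 | dichloro(10-methyl-1,4-dioxaspiro[4.5]dec-7-en-7-yl)cerium (racemic) | Cl[Ce](Cl)C1=CCC(C)C2(OCCO2)C1 | intermediate (not isolated)
9 | 8,8-dimethyl-7-(10-methyl-1,4-dioxaspiro[4.5]dec-7-en-7-yl)-1,4-dioxaspiro[4.4]nonan-7-ol (mixture of the four stereoisomers) | OC1(CC2(OCCO2)CC1(C)C)C3=CCC(C)C4(OCCO4)C3 | intermediate
10 | (6S,7R)-7-bromo-5,5,9-trimethylspiro[5.5]undecane-1,3,10-trione 3,10-bis(ethylene ketal) (C9 epimers) | O=C1CC2(OCCO2)CC(C)(C)[C@]13[C@H](Br)CC(C)C4(OCCO4)C3 | intermediate
11 | (6R)-5,5,9-trimethylspiro[5.5]undecane-1,3,10-trione 3,10-bis(ethylene ketal) (C9 epimers) | O=C1CC2(OCCO2)CC(C)(C)[C@]13CCC(C)C4(OCCO4)C3 | intermediate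
12 | (6R)-5,5,9-trimethylspiro[5.5]undecane-1,3,10-trione (C9 epimers, enolised 1,3-dione) | O=C1CC(=O)CC(C)(C)[C@]12CCC(C)C(=O)C2 | intermediate (not isolated)
13 | (6R)-3-(2-methylpropoxy)-5,5,9-trimethylspiro[5.5]undec-2-ene-1,10-dione (C9 epimers) | O=C1C=C(OCC(C)C)CC(C)(C)[C@]12CCC(C)C(=O)C2 | intermediate
14 | (6R)-3-(2-methylpropoxy)-5,5,9-trimethylspiro[5.5]undeca-2,8-diene-1,10-dione | O=C1C=C(OCC(C)C)CC(C)(C)[C@]12CC=C(C)C(=O)C2 | intermediate
15 | lithium (6R)-3-(2-methylpropoxy)-5,5,9-trimethyl-1-oxospiro[5.5]undeca-2,9-dien-10-olate | O=C1C=C(OCC(C)C)CC(C)(C)[C@]12CCC(C)=C(O[Li])C2 | intermediate (not isolated)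
16 | (6R)-3-(2-methylpropoxy)-5,5,9-trimethyl-1-oxospiro[5.5]undeca-2,9-dien-10-yl trifluoromethanesulfonate | O=C1C=C(OCC(C)C)CC(C)(C)[C@]12CCC(C)=C(OS(=O)(=O)C(F)(F)F)C2 | intermediate
17 | (6R)-10-bromo-3-(2-methylpropoxy)-5,5,9-trimethylspiro[5.5]undeca-2,9-dien-1-one | O=C1C=C(OCC(C)C)CC(C)(C)[C@]12CCC(C)=C(Br)C2 | intermediate
18 | (6R)-10-bromo-3-(2-methylpropoxy)-1,5,5,9-tetramethylspiro[5.5]undeca-2,9-dien-1-ol (C1 epimers) | CC1(O)C=C(OCC(C)C)CC(C)(C)[C@]12CCC(C)=C(Br)C2 | intermediate (not isolated)
19 | (6R)-10-bromo-1,5,5,9-tetramethylspiro[5.5]undeca-1,9-dien-3-one | CC1=CC(=O)CC(C)(C)[C@]12CCC(C)=C(Br)C2 | intermediate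
20 | N'-[(6R)-10-bromo-1,5,5,9-tetramethylspiro[5.5]undeca-1,9-dien-3-ylidene]-4-methylbenzenesulfonohydrazide | CC1=CC(=NNS(=O)(=O)c3ccc(C)cc3)CC(C)(C)[C@]12CCC(C)=C(Br)C2 | intermediate
21 | [(6S)-10-bromo-1,5,5,9-tetramethylspiro[5.5]undeca-1,3,9-trien-3-yl]lithium | CC1=CC([Li])=CC(C)(C)[C@]12CCC(C)=C(Br)C2 | intermediate (not isolated)
22 | (6S)-10-bromo-1,5,5,9-tetramethylspiro[5.5]undeca-1,3,9-triene | CC1=CC=CC(C)(C)[C@]12CCC(C)=C(Br)C2 | intermediate
23 | (3S,4S,6S)-4,10-dibromo-1,5,5,9-tetramethylspiro[5.5]undeca-1,9-dien-3-ol | CC1=C[C@H](O)[C@@H](Br)C(C)(C)[C@]12CCC(C)=C(Br)C2 | target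

**Step count and risks**

Total: 14 steps. Longest linear sequence: 13 steps (4 → 5 → 6 → 9 → 10 → 11 → 13 → 14 → 16 → 17 → 19 → 20 → 22 → 23).

Steps most likely to fail:

Step 5 (the step proposed as a new method).
- Bromine delivery may not be face-selective for both carbinol epimers, since the two enantiomers of the carbinol present the hydroxyl group differently to the catalyst; one may react unselectively or be left behind by kinetic resolution.
- The bromonium ion may be consumed by proton loss or by ketal participation instead of C5 migration.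
- Migration may be slow because the new bond joins two quaternary carbons and C5 must enter axially next to the ring-B ketal.
- Fallback, by known chemistry: from 9 the rearrangement is run without the chiral catalyst (NBS, NaHCO3, CH2Cl2, 0 °C), a racemic halonium semipinacol ring expansion, to give racemic 7-bromo-5,5,9-trimethylspiro[5.5]undecane-1,3,10-trione 3,10-bis(ethylene ketal) F1. This is taken through the conditions of steps 6 to 8 by way of the racemic debrominated bis-ketal F2, the racemic trione F3, the racemic vinylogous ester F4 and the racemic enedione F5. F5, the first compound without the C9 centre, is resolved by preparative chromatography on a chiral stationary phase. The (6R) enantiomer is 14, where the route is rejoined; the (6S) enantiomer F6 is set aside.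

Step 14.
- Bromonium formation at C4 may show poor facial selectivity.
- Water may capture the allyl cation at C1 (1,4-addition).
- The reagent may attack the ring-B alkene.
- Fallback: from 19, kinetic deprotonation at C4 and silylation (LDA, TMSCl, THF, −78 °C) gives the silyl dienol ether F7. NBS converts F7 into the α′-bromo enone F8, whose equatorial bromide cis to C11 should also be the more stable C4 epimer, so a kinetic mixture can be equilibrated with catalytic DBU. Reduction with NaBH4/CeCl3·7H2O in MeOH at −78 °C then gives 23 together with its C3 epimer, the cis-bromohydrin F9. F9 is separated and returned to F8 by Dess–Martin oxidation. The route is rejoined at 23.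

Step 10.
- Oxidative addition into the hindered, tetrasubstituted enol triflate may be slow.
- Halide exchange may stop short of completion, or the triflate may be lost by reduction.
- Fallback: from 16, Pd(PPh3)4-catalysed coupling with (Me3Sn)2 and LiCl in dioxane at 90 °C gives the alkenylstannane F10. Ipso-bromodestannylation of F10 with NBS in CH2Cl2 at −78 °C gives 17, where the route is rejoined.

**Further compounds**

F1 | step 5 | rac-(6S*,7R*)-7-bromo-5,5,9-trimethylspiro[5.5]undecane-1,3,10-trione 3,10-bis(ethylene ketal) (racemate, C9 epimers) | O=C1CC2(OCCO2)CC(C)(C)[C@]13[C@H](Br)CC(C)C4(OCCO4)C3.O=C1CC2(OCCO2)CC(C)(C)[C@@]13[C@@H](Br)CC(C)C4(OCCO4)C3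
F2 | step 5 | rac-5,5,9-trimethylspiro[5.5]undecane-1,3,10-trione 3,10-bis(ethylene ketal) (C9 epimers) | O=C1CC2(OCCO2)CC(C)(C)C13CCC(C)C4(OCCO4)C3
F3 | step 5 | rac-5,5,9-trimethylspiro[5.5]undecane-1,3,10-trione (C9 epimers) | O=C1CC(=O)CC(C)(C)C12CCC(C)C(=O)C2
F4 | step 5 | rac-3-(2-methylpropoxy)-5,5,9-trimethylspiro[5.5]undec-2-ene-1,10-dione (C9 epimers) | O=C1C=C(OCC(C)C)CC(C)(C)C12CCC(C)C(=O)C2
F5 | step 5 | rac-3-(2-methylpropoxy)-5,5,9-trimethylspiro[5.5]undeca-2,8-diene-1,10-dione | O=C1C=C(OCC(C)C)CC(C)(C)C12CC=C(C)C(=O)C2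
F6 | step 5 | (6S)-3-(2-methylpropoxy)-5,5,9-trimethylspiro[5.5]undeca-2,8-diene-1,10-dione | O=C1C=C(OCC(C)C)CC(C)(C)[C@@]12CC=C(C)C(=O)C2
F7 | step 14 | {[(6S)-10-bromo-1,5,5,9-tetramethylspiro[5.5]undeca-1,3,9-trien-3-yl]oxy}trimethylsilane | CC1=CC(O[Si](C)(C)C)=CC(C)(C)[C@]12CCC(C)=C(Br)C2
F8 | step 14 | (4S,6S)-4,10-dibromo-1,5,5,9-tetramethylspiro[5.5]undeca-1,9-dien-3-one | CC1=CC(=O)[C@@H](Br)C(C)(C)[C@]12CCC(C)=C(Br)C2
F9 | step 14 | (3R,4S,6S)-4,10-dibromo-1,5,5,9-tetramethylspiro[5.5]undeca-1,9-dien-3-ol | CC1=C[C@@H](O)[C@@H](Br)C(C)(C)[C@]12CCC(C)=C(Br)C2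
F10 | step 10 | (6R)-3-(2-methylpropoxy)-5,5,9-trimethyl-10-(trimethylstannyl)spiro[5.5]undeca-2,9-dien-1-one | O=C1C=C(OCC(C)C)CC(C)(C)[C@]12CCC(C)=C([Sn](C)(C)C)C2
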